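**Strategy**

The C40 polyene is cut at the C10–C11 single bond (carotenoid numbering; ring A = 3,4-dihydroxy ring, ring B = 3′-hydroxy ring). In one pot, zirconium-catalysed syn-methylalumination of a C13 enyne (ring A–C7=C8–C9≡C10) installs the C9 methyl and the E-C9=C10 bond, and the resulting C10–Al bond is cross-coupled (Pd/Zn) with a C26 heptaenyl iodide (C11–I). The step exploits the methyl-branched C9=C10 alkene next to C10–C11. Both rings derive from racemic α-ionone: the (3S,6S)-3-hydroxy enantiomer gives ring A by hydroxyl-directed epoxidation and base-induced epoxide opening, the (3R,6R) enantiomer gives ring B after Mitsunobu inversion.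

Key step: step 16

Remark (numbering): carotenoid locants are used throughout; ionone-type intermediates carry ring atoms C1–C6 and side-chain atoms C7–C10.
Remark (racemates): compounds 1–5 are racemic; for 4 and 5 the SMILES shows the (3R,6R) enantiomer of the racemate.
Remark (assumption): the lipase is taken to follow the Kazlauskas rule with CH2–C(CH3)2 as the large and CH= as the medium substituent, so the (3S)-alcohol is acetylated; with the opposite preference ester and alcohol only exchange roles and the methanolysis of step 6 moves to the other arm.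

**Route**

Step 1
Reactants: 1 (±)-α-ionone
Product: 2 (±)-α-ionone ethylene ketal
Conditions: HOCH2CH2OH, HC(OEt)3, p-TsOH (cat.), rt
Reagents that add atoms: ethylene glycol, OCCO
Why: Acid-catalysed ketalisation with the orthoformate as water scavenger should mask the side-chain carbonyl, so that only the ring carbonyl made in step 2 is reduced in step 3.

Step 2
Reactants: 2 (±)-α-ionone ethylene ketal
Product: 3 (±)-3-oxo-α-ionone ethylene ketal
Conditions: t-BuOOH (70% aq.), NaOCl (aq.), K2CO3, MeCN, 0 °C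
Reagents that add atoms: tert-butyl hydroperoxide, CC(C)(C)OO
Why: Radical allylic C–H oxidation should attack C3, the only unhindered allylic methylene (C6–H is flanked by the quaternary C1 and the C5 methyl), and the ketal is stable in the basic medium.

Step 3
Reactants: 3 (±)-3-oxo-α-ionone ethylene ketal
Product: 4 (±)-(3R*,6R*)-3-hydroxy-α-ionone ethylene ketal
Conditions: K[HB(s-Bu)3] (K-Selectride), THF, −78 °C; H2O
Reagents that add atoms: none
Why: 1,2-Reduction of the β,β-disubstituted ring enone by the bulky hydride should occur anti to the axial C1 methyl, so the new C3 hydroxyl lies trans to the C6 side chain (substrate control; the minor cis isomer is removed by chromatography).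

Step 4
Reactants: 4 (±)-(3R*,6R*)-3-hydroxy-α-ionone ethylene ketal
Product: 5 (±)-(3R*,6R*)-3-hydroxy-α-ionone
Conditions: PPTS (cat.), THF/H2O, rt
Reagents that add atoms: water, O
Why: Mild acid-catalysed ketal hydrolysis should free the enone carbonyl without ionising the ring allylic alcohol.

Step 5
Reactants: 5 (±)-(3R*,6R*)-3-hydroxy-α-ionone
Product: 6 (3S,6S)-3-acetoxy-α-ionone and 7 (3R,6R)-3-hydroxy-α-ionone (unreacted enantiomer, recovered)
Conditions: lipase AK (Pseudomonas fluorescens), vinyl acetate, t-BuOMe, 30 °C, stopped near half conversion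
Reagents that add atoms: vinyl acetate, CC(=O)OC=C
Why: Lipase-catalysed kinetic resolution by transesterification should acetylate the (3S)-alcohol (Kazlauskas rule) and leave 7, which fixes the absolute configuration of both arms; ester and alcohol are separated by chromatography.

Step 6
Reactants: 6 (3S,6S)-3-acetoxy-α-ionone
Product: 8 (3S,6S)-3-hydroxy-α-ionone
Conditions: K2CO3 (cat.), MeOH, 0 °C to rt
Reagents that add atoms: none
Why: Base-catalysed methanolysis of the acetate (transesterification) cleaves the acyl–oxygen bond and leaves C3 untouched.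

Step 7
Reactants: 8 (3S,6S)-3-hydroxy-α-ionone
Product: 9 (3S,4S,5R,6S)-4,5-epoxy-3-hydroxy-4,5-dihydro-α-ionone
Conditions: VO(acac)2 (cat.), t-BuOOH (in decane), toluene, 0 °C to rt
Reagents that add atoms: tert-butyl hydroperoxide, CC(C)(C)OO
Why: Hydroxyl-directed epoxidation should deliver oxygen to the C4=C5 alkene from the face of the 3-OH, which is also the face opposite the C6 side chain, setting C4 and C5, while the electron-poor side-chain alkene does not react.

Step 8
Reactants: 9 (3S,4S,5R,6S)-4,5-epoxy-3-hydroxy-4,5-dihydro-α-ionone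
Product: 10 (3S,4R)-3,4-dihydroxy-β-ionone
Conditions: NaOMe, MeOH, rt
Reagents that add atoms: none
Why: Vinylogous E1cB epoxide opening: methoxide removes C6–H (γ to the enone) and the dienolate expels the C5–O bond, giving the C5=C6 alkene and a C4 hydroxyl that stays cis to the 3-OH, while the C6 stereocentre is erased by design.

Step 9
Reactants: 10 (3S,4R)-3,4-dihydroxy-β-ionone
Product: 11 (3S,4R)-3,4-bis(tert-butyldimethylsilyloxy)-β-ionone
Conditions: TBSOTf (2.5 equiv), 2,6-lutidine, CH2Cl2, −78 to 0 °C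
Reagents that add atoms: tert-butyldimethylsilyl triflate, CC(C)(C)[Si](C)(C)OS(=O)(=O)C(F)(F)F
Why: Silylation with the silyl triflate should protect both hydroxyls of the cis-diol, including the hindered allylic C4–OH, at a temperature where the methyl ketone is not enolised.

Step 10
Reactants: 11 (3S,4R)-3,4-bis(tert-butyldimethylsilyloxy)-β-ionone
Product: 13 ring A enyne, via enol phosphate 12 (not isolated)
Conditions: LiN(i-Pr)2 (1.1 equiv), THF, −78 °C; ClP(O)(OEt)2, −78 °C to rt; then LiN(i-Pr)2 (2.3 equiv), −78 °C to rt; H2O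
Reagents that add atoms: none
Why: Negishi methyl ketone-to-alkyne conversion: kinetic deprotonation of the C10 methyl, O-phosphorylation and base-induced β-elimination of diethyl phosphate should give the terminal enyne.

Step 11
Reactants: 7 (3R,6R)-3-hydroxy-α-ionone
Product: 15 (3S,6R)-3-hydroxy-α-ionone, via nitrobenzoate ester 14 (not isolated)
Conditions: PPh3, DIAD, 4-O2NC6H4CO2H, THF, 0 °C to rt; then K2CO3, MeOH, 0 °C
Reagents that add atoms: 4-nitrobenzoic acid, OC(=O)c1ccc(cc1)[N+](=O)[O-]
Why: Mitsunobu reaction: SN2 displacement at the activated allylic C3 by 4-nitrobenzoate inverts C3 from R to S, and mild methanolysis of the ester should give the 3,6-cis alcohol with C6 untouched.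

Step 12
Reactants: 15 (3S,6R)-3-hydroxy-α-ionone
Product: 16 (3S,6R)-3-(tert-butyldimethylsilyloxy)-α-ionone
Conditions: TBSCl, imidazole, DMF, rt
Reagents that add atoms: tert-butyldimethylsilyl chloride, CC(C)(C)[Si](C)(C)Cl
Why: Standard silylation of the secondary allylic alcohol gives a group that survives amide bases and organoalanes and is removed by fluoride at the end.

Step 13
Reactants: 16 (3S,6R)-3-(tert-butyldimethylsilyloxy)-α-ionone
Product: 18 ring B enyne, via enol phosphate 17 (not isolated)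
Conditions: LiN(i-Pr)2 (1.1 equiv), THF, −78 °C; ClP(O)(OEt)2, −78 °C to rt; then LiN(i-Pr)2 (2.2 equiv), −78 to 0 °C; H2O
Reagents that add atoms: none
Why: The same Negishi methyl ketone-to-alkyne conversion, kept at or below 0 °C in the elimination stage so that the hindered, doubly allylic C6′–H is not deprotonated and C6′ keeps its configuration.

Step 14
Reactants: 19 (2E,4E,6E)-2,7-dimethylocta-2,4,6-trienedial
Product: 20 (1E,3E,5E,7E,9E)-1,10-diiodo-3,8-dimethyldeca-1,3,5,7,9-pentaene
Conditions: CHI3, CrCl2, THF/1,4-dioxane, 0 °C to rt, dark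
Reagents that add atoms: iodoform, IC(I)I
Why: Twofold Takai iodo-olefination: the geminal dichromium reagent from CHI3 and CrCl2 should convert each aldehyde into an (E)-vinyl iodide, adding C11 and C11′.

Step 15
Reactants: 18 ring B enyne; 20 (1E,3E,5E,7E,9E)-1,10-diiodo-3,8-dimethyldeca-1,3,5,7,9-pentaene
Product: 22 C26 heptaenyl iodide, via ring B dienylalane 21 (not isolated)
Conditions: Me3Al, Cp2ZrCl2 (cat.), ClCH2CH2Cl, rt; evaporate; then 20 (3 equiv), ZnCl2, Pd2(dba)3 (cat.), P(2-furyl)3, THF, rt, dark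
Reagents that add atoms: trimethylaluminium, C[Al](C)C
Why: Negishi zirconium-catalysed syn-methylalumination of the terminal alkyne followed by Pd/Zn-catalysed alkenyl–alkenyl coupling should form C9′–CH3 and C10′–C11′ with E geometry, the threefold excess of the symmetric diiodide restricting coupling to one terminus (surplus 20 is recovered).

Step 16
Reactants: 13 ring A enyne; 22 C26 heptaenyl iodide
Product: 24 tris(tert-butyldimethylsilyl) ether of the target, via ring A dienylalane 23 (not isolated)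
Conditions: 13 (1.3 equiv), Me3Al, Cp2ZrCl2 (cat.), ClCH2CH2Cl, rt; evaporate; then 22, ZnCl2, Pd2(dba)3 (cat.), P(2-furyl)3, THF, rt, dark
Reagents that add atoms: trimethylaluminium, C[Al](C)C
Why: Cp2ZrCl2-catalysed methylalumination of the terminal alkyne of 13 adds CH3 to C9 and aluminium to C10 in a syn fashion to give the (E)-dienylalane 23, and after removal of excess Me3Al, oxidative addition of zerovalent palladium into the C11–I bond of 22, zinc-mediated transmetalation of the C10 alkenyl group and reductive elimination forge the C10–C11 sp2–sp2 bond with retention at both carbons. The closest known reaction type is the Negishi zirconium-catalysed carboalumination with palladium–zinc cross-coupling, as used for all-E polyenes. No ring is closed and no stereocentre is formed; the four existing stereocentres are remote from the reacting carbons and are not touched. The step needs methyl delivery to C9, which the terminal alkyne secures because aluminium goes to the unsubstituted terminus, and E geometry at C9=C10, which the syn addition secures. It also needs a single electrophilic site, secured because 22 carries only one C–I bond, and tolerance of the silyl ethers, which carry no acidic hydrogen. The excess of the small fragment 13 protects the more valuable 22.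

Step 17
Reactants: 24 tris(tert-butyldimethylsilyl) ether of the target
Product: 25 (3S,4R,3′S,6′R)-β,ε-carotene-3,4,3′-triol
Conditions: Bu4NF, THF, rt, dark, argon
Reagents that add atoms: none
Why: Fluoride-induced desilylation should cleave the three silyl ethers under non-acidic conditions, which preserves the acid-labile allylic C4 and C3′ alcohols and the polyene.

**Compound list**

1 | (±)-α-ionone, (E)-4-(2,6,6-trimethylcyclohex-2-en-1-yl)but-3-en-2-one (racemate) | CC1=CCCC(C)(C)C1/C=C/C(C)=O | starting material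
2 | (±)-α-ionone ethylene ketal, 2-methyl-2-[(E)-2-(2,6,6-trimethylcyclohex-2-en-1-yl)ethenyl]-1,3-dioxolane | CC1=CCCC(C)(C)C1/C=C/C1(C)OCCO1 | intermediate
3 | (±)-3-oxo-α-ionone ethylene ketal, 3,5,5-trimethyl-4-[(E)-2-(2-methyl-1,3-dioxolan-2-yl)ethenyl]cyclohex-2-en-1-one | CC1=CC(=O)CC(C)(C)C1/C=C/C1(C)OCCO1 | intermediate
4 | (±)-(3R*,6R*)-3-hydroxy-α-ionone ethylene ketal (3-OH trans to the C6 side chain; racemate, (3R,6R) drawn) | CC1=C[C@H](O)CC(C)(C)[C@H]1/C=C/C1(C)OCCO1 | intermediate
5 | (±)-(3R*,6R*)-3-hydroxy-α-ionone, (E)-4-(4-hydroxy-2,6,6-trimethylcyclohex-2-en-1-yl)but-3-en-2-one with 3-OH trans to the side chain (racemate, (3R,6R) drawn) | CC1=C[C@H](O)CC(C)(C)[C@H]1/C=C/C(C)=O | intermediate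
6 | (3S,6S)-3-acetoxy-α-ionone, (1S,4S)-3,5,5-trimethyl-4-[(E)-3-oxobut-1-en-1-yl]cyclohex-2-en-1-yl acetate | CC1=C[C@@H](OC(C)=O)CC(C)(C)[C@@H]1/C=C/C(C)=O | intermediate
7 | (3R,6R)-3-hydroxy-α-ionone (trans) | CC1=C[C@H](O)CC(C)(C)[C@H]1/C=C/C(C)=O | intermediate
8 | (3S,6S)-3-hydroxy-α-ionone (trans) | CC1=C[C@@H](O)CC(C)(C)[C@@H]1/C=C/C(C)=O | intermediate
9 | (3S,4S,5R,6S)-4,5-epoxy-3-hydroxy-4,5-dihydro-α-ionone (epoxide oxygen cis to 3-OH, trans to the side chain) | C[C@]12O[C@H]1[C@@H](O)CC(C)(C)[C@@H]2/C=C/C(C)=O | intermediate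
10 | (3S,4R)-3,4-dihydroxy-β-ionone, (E)-4-[(3R,4S)-3,4-dihydroxy-2,6,6-trimethylcyclohex-1-en-1-yl]but-3-en-2-one (cis-diol) | CC(=O)/C=C/C1=C(C)[C@@H](O)[C@@H](O)CC1(C)C | intermediate
11 | (3S,4R)-3,4-bis(tert-butyldimethylsilyloxy)-β-ionone | CC(=O)/C=C/C1=C(C)[C@@H](O[Si](C)(C)C(C)(C)C)[C@@H](O[Si](C)(C)C(C)(C)C)CC1(C)C | intermediate
12 | diethyl enol phosphate of 11, diethyl (3E)-4-[ring A]buta-1,3-dien-2-yl phosphate | C=C(OP(=O)(OCC)OCC)/C=C/C1=C(C)[C@@H](O[Si](C)(C)C(C)(C)C)[C@@H](O[Si](C)(C)C(C)(C)C)CC1(C)C | intermediate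
13 | ring A enyne, (E)-1-[(3R,4S)-3,4-bis(tert-butyldimethylsilyloxy)-2,6,6-trimethylcyclohex-1-en-1-yl]but-1-en-3-yne | C#C/C=C/C1=C(C)[C@@H](O[Si](C)(C)C(C)(C)C)[C@@H](O[Si](C)(C)C(C)(C)C)CC1(C)C | intermediate
14 | (3S,6R)-3-(4-nitrobenzoyloxy)-α-ionone | CC1=C[C@@H](OC(=O)c2ccc(cc2)[N+](=O)[O-])CC(C)(C)[C@H]1/C=C/C(C)=O | intermediate
15 | (3S,6R)-3-hydroxy-α-ionone (3-OH cis to the side chain) | CC1=C[C@@H](O)CC(C)(C)[C@H]1/C=C/C(C)=O | intermediate
16 | (3S,6R)-3-(tert-butyldimethylsilyloxy)-α-ionone | CC1=C[C@@H](O[Si](C)(C)C(C)(C)C)CC(C)(C)[C@H]1/C=C/C(C)=O | intermediate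
17 | diethyl enol phosphate of 16 | CC1=C[C@@H](O[Si](C)(C)C(C)(C)C)CC(C)(C)[C@H]1/C=C/C(=C)OP(=O)(OCC)OCC | intermediate
18 | ring B enyne, tert-butyl{[(1S,4R)-4-[(E)-but-1-en-3-yn-1-yl]-3,5,5-trimethylcyclohex-2-en-1-yl]oxy}dimethylsilane | CC1=C[C@@H](O[Si](C)(C)C(C)(C)C)CC(C)(C)[C@H]1/C=C/C#C | intermediate
19 | (2E,4E,6E)-2,7-dimethylocta-2,4,6-trienedial (C10 dialdehyde) | O=C/C(C)=C/C=C/C=C(C)/C=O | starting material
20 | (1E,3E,5E,7E,9E)-1,10-diiodo-3,8-dimethyldeca-1,3,5,7,9-pentaene | I/C=C/C(C)=C/C=C/C=C(C)/C=C/I | intermediate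
21 | ring B dienylalane, dimethyl[(1E,3E)-2-methyl-4-(ring B)buta-1,3-dien-1-yl]alane | CC1=C[C@@H](O[Si](C)(C)C(C)(C)C)CC(C)(C)[C@H]1/C=C/C(C)=C/[Al](C)C | intermediate
22 | C26 heptaenyl iodide, tert-butyl{[(1S,4R)-4-[(1E,3E,5E,7E,9E,11E,13E)-14-iodo-3,7,12-trimethyltetradeca-1,3,5,7,9,11,13-heptaen-1-yl]-3,5,5-trimethylcyclohex-2-en-1-yl]oxy}dimethylsilane | CC1=C[C@@H](O[Si](C)(C)C(C)(C)C)CC(C)(C)[C@H]1/C=C/C(C)=C/C=C/C(C)=C/C=C/C=C(C)/C=C/I | intermediate
23 | ring A dienylalane, dimethyl[(1E,3E)-2-methyl-4-(ring A)buta-1,3-dien-1-yl]alane | C[Al](C)/C=C(C)/C=C/C1=C(C)[C@@H](O[Si](C)(C)C(C)(C)C)[C@@H](O[Si](C)(C)C(C)(C)C)CC1(C)C | intermediate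
24 | (3S,4R,3′S,6′R)-3,4,3′-tris(tert-butyldimethylsilyloxy)-β,ε-carotene | CC1=C[C@@H](O[Si](C)(C)C(C)(C)C)CC(C)(C)[C@H]1/C=C/C(C)=C/C=C/C(C)=C/C=C/C=C(C)/C=C/C=C(C)/C=C/C1=C(C)[C@@H](O[Si](C)(C)C(C)(C)C)[C@@H](O[Si](C)(C)C(C)(C)C)CC1(C)C | intermediate
25 | (3S,4R,3′S,6′R)-β,ε-carotene-3,4,3′-triol | CC1=C[C@@H](O)CC(C)(C)[C@H]1/C=C/C(C)=C/C=C/C(C)=C/C=C/C=C(C)/C=C/C=C(C)/C=C/C1=C(C)[C@@H](O)[C@@H](O)CC1(C)C | target

**Step count and risks**

Total step count: 17. Longest linear sequence: 12 steps (steps 1–10, 16, 17).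

Steps most likely to fail:

1. Step 16. The dienylalane may be protonated before it transfers its alkenyl group, or the aluminium-to-zinc-to-palladium transfer may be slow enough for the polyenyl iodide to isomerise or homocouple; the Lewis-acidic medium may also ionise the allylic C4 silyl ether during carboalumination. The fallback sets out from 13 and comes back at 24. The alane 23 made from 13 is quenched with I2 to give the ring A dienyl iodide F1. Iodine–lithium exchange (t-BuLi, Et2O, −78 °C) and trapping with Bu3SnCl give the ring A dienylstannane F2, which is purified. A Stille coupling of F2 with 22 (Pd2(dba)3, AsPh3, NMP, rt) should then give 24.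

2. Step 15. Site control may be lost, the second C–I terminus coupling as well, and the polyenyl diiodide may isomerise or decompose in light. The fallback sets out from 16 and 19 and comes back at 22. Addition of CH2=CHMgBr to 16 gives the tertiary vinyl carbinol F3. Treatment with PPh3·HBr in MeOH/CH2Cl2 gives, by allylic transposition, the C15 phosphonium bromide F4. A Wittig reaction of F4 with an excess of 19 (NaOMe, CH2Cl2/MeOH) gives the C25 aldehyde F5. Takai iodo-olefination of F5 (CHI3, CrCl2) should then give 22.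

3. Step 5. The enzyme may discriminate the enantiomers too weakly, so that both fractions stay partly racemic. The fallback sets out from 5 and comes back at 8 and 7. Esterification of 5 with (S)-O-methylmandelic acid (DCC, DMAP cat., CH2Cl2) gives the diastereomeric esters (3S,6S)-mandelate F6 and (3R,6R)-mandelate F7, which are separated by chromatography. Methanolysis (K2CO3, MeOH) of F6 gives 8 and of F7 gives 7.

Further compounds
F1 | step 16 | ring A dienyl iodide, (1E,3E)-1-iodo-2-methyl-4-[(3R,4S)-3,4-bis(tert-butyldimethylsilyloxy)-2,6,6-trimethylcyclohex-1-en-1-yl]buta-1,3-diene | I/C=C(C)/C=C/C1=C(C)[C@@H](O[Si](C)(C)C(C)(C)C)[C@@H](O[Si](C)(C)C(C)(C)C)CC1(C)C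
F2 | step 16 | ring A dienylstannane, tributyl[(1E,3E)-2-methyl-4-(ring A)buta-1,3-dien-1-yl]stannane | CCCC[Sn](CCCC)(CCCC)/C=C(C)/C=C/C1=C(C)[C@@H](O[Si](C)(C)C(C)(C)C)[C@@H](O[Si](C)(C)C(C)(C)C)CC1(C)C
F3 | step 15 | tertiary vinyl carbinol, (E)-3-methyl-1-[(1R,4S)-4-(tert-butyldimethylsilyloxy)-2,6,6-trimethylcyclohex-2-en-1-yl]penta-1,4-dien-3-ol (C9 epimers) | CC1=C[C@@H](O[Si](C)(C)C(C)(C)C)CC(C)(C)[C@H]1/C=C/C(C)(O)C=C
F4 | step 15 | C15 phosphonium bromide, [(2E,4E)-3-methyl-5-(ring B)penta-2,4-dien-1-yl]triphenylphosphonium bromide | CC1=C[C@@H](O[Si](C)(C)C(C)(C)C)CC(C)(C)[C@H]1/C=C/C(C)=C/C[P+](c2ccccc2)(c2ccccc2)c2ccccc2.[Br-]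
F5 | step 15 | C25 aldehyde, (2E,4E,6E,8E,10E,12E)-2,7,11-trimethyl-13-(ring B)trideca-2,4,6,8,10,12-hexaenal | CC1=C[C@@H](O[Si](C)(C)C(C)(C)C)CC(C)(C)[C@H]1/C=C/C(C)=C/C=C/C(C)=C/C=C/C=C(C)/C=O
F6 | step 5 | (3S,6S)-3-[(S)-2-methoxy-2-phenylacetoxy]-α-ionone | CC1=C[C@@H](OC(=O)[C@@H](OC)c2ccccc2)CC(C)(C)[C@@H]1/C=C/C(C)=O
F7 | step 5 | (3R,6R)-3-[(S)-2-methoxy-2-phenylacetoxy]-α-ionone | CC1=C[C@H](OC(=O)[C@@H](OC)c2ccccc2)CC(C)(C)[C@H]1/C=C/C(C)=O
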